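## Retrosynthetic overview
1. The target comes from its dimethyl ester by a double saponification at the end. The diester comes from a ring B hydroquinone, whose free, non-chelated C5–OH is methylated selectively.
2. Key C–C disconnection is the ring B C6–C1' (aryl–heptyl) bond. It leads to an aryloxy(methoxycarbonyl)-1,4-benzoquinone (electrophilic C6) and the nitronate of 1-nitroheptane (reversed-polarity d1 carbon). The nitro group leaves as nitrite, so the chain arrives at the alkane level.
3. The quinone comes from oxidative demethylation of a 2,5-dimethoxy diaryl ether. That ether comes from Ullmann C–O coupling of the ring A phenol with methyl 4-bromo-2,5-dimethoxybenzoate.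
4. The ring A phenol comes from iodine/methanol aromatisation of a cyclohexane-1,3-dione ester, made by Michael–Dieckmann union of ethyl (E)-dec-2-enoate and methyl acetoacetate.
5. Ring order: ring A is the only ring built (first, steps 1–2). Ring B is bought as an arene, dearomatised to the quinone for the key step, and re-aromatised by reduction.

Assumption: the target has no stereocentre and the diaryl ether axis is not configurationally stable, so it is one achiral compound and no enantiocontrol is needed.

Ring B locants used below: C1 carboxyl carbon, C2 OH, C3 H, C4 O-aryl, C5 OMe, C6 heptyl.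

## Route

Step 1
Reactants: 1 ethyl (E)-dec-2-enoate; 2 methyl acetoacetate
Product: 5 methyl 6-heptyl-2-hydroxy-4-oxocyclohex-2-ene-1-carboxylate (racemic; mainly trans), via Michael adduct 3 (not isolated), via sodium enolate 4 (not isolated)
Conditions: NaOMe (1.2 equiv), MeOH, reflux, 20 h; then 2 M HCl, 0 °C
Reagents that add atoms: none
Why: Michael addition of the acetoacetate enolate to the enoate β-carbon and Dieckmann (intramolecular Claisen) attack of the acetyl CH3 enolate on the chain ester close the six-membered ring, pulled forward by formation of the stabilised 1,3-dione enolate 4; the two stereocentres arise without control (racemic) and are erased in step 2.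

Step 2
Reactants: 5 methyl 6-heptyl-2-hydroxy-4-oxocyclohex-2-ene-1-carboxylate
Product: 7 methyl 2-heptyl-6-hydroxy-4-methoxybenzoate, via methyl enol ether 6 (not isolated)
Conditions: I2 (1.2 equiv), MeOH, reflux, 16 h
Reagents that add atoms: methanol, CO
Why: Iodine–methanol oxidative aromatisation of a cyclohexane-1,3-dione: acid-catalysed enol ether formation takes place at the unhindered C4 carbonyl while C2 stays tied up as the chelated β-keto ester enol, α-iodination and loss of HI then aromatise 6, and the resulting chelated phenol is not etherified under these conditions.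

Step 3
Reactants: 8 methyl 2,5-dimethoxybenzoate
Product: 9 methyl 4-bromo-2,5-dimethoxybenzoate
Conditions: Br2 (1.05 equiv), AcOH, rt, 3 h
Reagents that add atoms: bromine, BrBr
Why: Electrophilic aromatic bromination: the 5-methoxy group directs ortho (the 2-methoxy group is drained by push–pull conjugation with the ester), and C4 is less hindered than C6.

Step 4
Reactants: 7 methyl 2-heptyl-6-hydroxy-4-methoxybenzoate; 9 methyl 4-bromo-2,5-dimethoxybenzoate
Product: 10 methyl 4-[3-heptyl-5-methoxy-2-(methoxycarbonyl)phenoxy]-2,5-dimethoxybenzoate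
Conditions: CuI (10 mol %), picolinic acid (20 mol %), K3PO4 (2 equiv), dry DMSO, 95 °C, Ar, 24 h
Reagents that add atoms: none
Why: Ullmann-type diaryl ether coupling on monovalent copper with the picolinate ligand, a system made for ortho-substituted partners, helped by the para ester that activates the C–Br bond.

Step 5
Reactants: 10 methyl 4-[3-heptyl-5-methoxy-2-(methoxycarbonyl)phenoxy]-2,5-dimethoxybenzoate
Product: 11 methyl 4-[3-heptyl-5-methoxy-2-(methoxycarbonyl)phenoxy]-3,6-dioxocyclohexa-1,4-diene-1-carboxylate
Conditions: (NH4)2Ce(NO3)6 (2.5 equiv), MeCN–H2O 3:1, 0 °C, 20 min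
Reagents that add atoms: water, O
Why: Oxidative demethylation of a hydroquinone dimethyl ether by tetravalent cerium (two one-electron oxidations, water attacking the two ipso carbons): ring B with three oxygen donors in a 1,2,4 array is oxidised far more easily than ring A, and the aryloxy group stays as a vinylogous ester.

Step 6
Reactants: 12 1-bromoheptane
Product: 13 1-nitroheptane
Conditions: NaNO2 (1.5 equiv), DMF, rt, 6 h; distil
Reagents that add atoms: sodium nitrite, [Na+].[O-]N=O
Why: Kornblum nitrite displacement, an SN2 reaction in which nitrite attacks the primary bromide mainly through nitrogen in a dipolar aprotic solvent; the minor heptyl nitrite is removed by distillation.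

Step 7 (key step)
Reactants: 11 methyl 4-[3-heptyl-5-methoxy-2-(methoxycarbonyl)phenoxy]-3,6-dioxocyclohexa-1,4-diene-1-carboxylate; 13 1-nitroheptane
Product: 18 methyl 2-heptyl-4-[3-heptyl-5-methoxy-2-(methoxycarbonyl)phenoxy]-3,6-dihydroxybenzoate, via potassium nitronate 14 (not isolated), via nitroheptyl hydroquinone 15 (not isolated), via ortho-quinone methide 16 (not isolated), via heptylquinone 17 (not isolated)
Conditions: 13 (1.05 equiv), KOtBu (1.05 equiv), THF–DMF 3:1, −40 °C; add 11, −40 °C, 1 h, then rt, 2 h; then aq Na2S2O4, EtOAc, rt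
Reagents that add atoms: none
Why: Proposed new method: the nitronate carbon of 14 is a reversed-polarity (d1, masked acyl-anion type) donor that attacks C6 of 11, the only ring carbon β to both the C2 quinone carbonyl and the ester (C3 is switched off by the neighbouring aryloxy donor and C4 is a less electrophilic vinylogous ester carbon), so two normally electrophilic carbons are joined; the adduct enolises to hydroquinone 15 (transient racemic stereocentre, destroyed at once), whose C5 phenoxide expels nitrite by E1cB on warming to give ortho-quinone methide 16, the tautomer of alkylquinone 17, and dithionite then gives 18; the closest known reaction type is Michael addition of primary nitroalkanes to enediones and activated quinones followed by loss of nitrous acid.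

Step 8
Reactants: 18 methyl 2-heptyl-4-[3-heptyl-5-methoxy-2-(methoxycarbonyl)phenoxy]-3,6-dihydroxybenzoate
Product: 19 methyl 2-heptyl-4-[3-heptyl-5-methoxy-2-(methoxycarbonyl)phenoxy]-6-hydroxy-3-methoxybenzoate
Conditions: MeI (1.1 equiv), K2CO3 (1.1 equiv), degassed acetone, 40 °C, Ar
Reagents that add atoms: iodomethane, CI
Why: Williamson etherification under chelation control: the C2–OH is locked in a hydrogen bond to the ester and its phenoxide is conjugated with it, so one equivalent of MeI takes the free C5–OH.

Step 9
Reactants: 19 methyl 2-heptyl-4-[3-heptyl-5-methoxy-2-(methoxycarbonyl)phenoxy]-6-hydroxy-3-methoxybenzoate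
Product: 21 4-(2-carboxy-3-heptyl-5-methoxyphenoxy)-2-heptyl-6-hydroxy-3-methoxybenzoic acid (target), via tripotassium salt 20 (not isolated)
Conditions: KOH (10 equiv), DMSO–H2O 4:1, 90 °C, Ar, 12 h; then 1 M HCl, 0 °C
Reagents that add atoms: potassium hydroxide, [K+].[OH-]
Why: Saponification of both di-ortho-substituted esters with poorly solvated hydroxide in DMSO, the standard answer to hindered benzoates; the acids stay as carboxylates while hot and are set free only in the cold, which avoids decarboxylation of the salicylic acid ring.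

## Compound list
1 | ethyl (E)-dec-2-enoate | CCCCCCC/C=C/C(=O)OCC | starting material
2 | methyl acetoacetate | CC(=O)CC(=O)OC | starting material
3 | 5-ethyl 1-methyl 2-acetyl-3-heptylpentanedioate (Michael adduct, racemic diastereomer mixture) | CCCCCCCC(CC(=O)OCC)C(C(C)=O)C(=O)OC | intermediate (not isolated)
4 | sodium enolate of methyl 6-heptyl-2,4-dioxocyclohexane-1-carboxylate (racemic) | CCCCCCCC1CC(=O)C=C([O-])C1C(=O)OC.[Na+] | intermediate (not isolated)
5 | methyl 6-heptyl-2-hydroxy-4-oxocyclohex-2-ene-1-carboxylate (racemic, mainly trans) | CCCCCCCC1CC(=O)C=C(O)C1C(=O)OC | intermediate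
6 | methyl 6-heptyl-4-methoxy-2-oxocyclohex-3-ene-1-carboxylate (racemic) | CCCCCCCC1CC(OC)=CC(=O)C1C(=O)OC | intermediate (not isolated)
7 | methyl 2-heptyl-6-hydroxy-4-methoxybenzoate (ring A phenol) | CCCCCCCc1cc(OC)cc(O)c1C(=O)OC | intermediate
8 | methyl 2,5-dimethoxybenzoate | COC(=O)c1cc(OC)ccc1OC | starting material
9 | methyl 4-bromo-2,5-dimethoxybenzoate | COC(=O)c1cc(OC)c(Br)cc1OC | intermediate
10 | methyl 4-[3-heptyl-5-methoxy-2-(methoxycarbonyl)phenoxy]-2,5-dimethoxybenzoate | CCCCCCCc1cc(OC)cc(Oc2cc(OC)c(C(=O)OC)cc2OC)c1C(=O)OC | intermediate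
11 | methyl 4-[3-heptyl-5-methoxy-2-(methoxycarbonyl)phenoxy]-3,6-dioxocyclohexa-1,4-diene-1-carboxylate | CCCCCCCc1cc(OC)cc(OC2=CC(=O)C(C(=O)OC)=CC2=O)c1C(=O)OC | intermediate
12 | 1-bromoheptane | CCCCCCCBr | starting material
13 | 1-nitroheptane | CCCCCCC[N+](=O)[O-] | intermediate
14 | potassium heptane-1-nitronate | CCCCCCC=[N+]([O-])[O-].[K+] | intermediate (not isolated)
15 | methyl 4-[3-heptyl-5-methoxy-2-(methoxycarbonyl)phenoxy]-3,6-dihydroxy-2-(1-nitroheptyl)benzoate (racemic; present as its potassium phenoxide, drawn neutral) | CCCCCCCc1cc(OC)cc(Oc2cc(O)c(C(=O)OC)c(C(CCCCCC)[N+](=O)[O-])c2O)c1C(=O)OC | intermediate (not isolated)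
16 | methyl 6-heptylidene-4-[3-heptyl-5-methoxy-2-(methoxycarbonyl)phenoxy]-2-hydroxy-5-oxocyclohexa-1,3-diene-1-carboxylate (alkene geometry not defined) | CCCCCCCc1cc(OC)cc(OC2=CC(O)=C(C(=O)OC)C(=CCCCCCC)C2=O)c1C(=O)OC | intermediate (not isolated)
17 | methyl 2-heptyl-4-[3-heptyl-5-methoxy-2-(methoxycarbonyl)phenoxy]-3,6-dioxocyclohexa-1,4-diene-1-carboxylate | CCCCCCCc1cc(OC)cc(OC2=CC(=O)C(C(=O)OC)=C(CCCCCCC)C2=O)c1C(=O)OC | intermediate (not isolated)
18 | methyl 2-heptyl-4-[3-heptyl-5-methoxy-2-(methoxycarbonyl)phenoxy]-3,6-dihydroxybenzoate | CCCCCCCc1cc(OC)cc(Oc2cc(O)c(C(=O)OC)c(CCCCCCC)c2O)c1C(=O)OC | intermediate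
19 | methyl 2-heptyl-4-[3-heptyl-5-methoxy-2-(methoxycarbonyl)phenoxy]-6-hydroxy-3-methoxybenzoate | CCCCCCCc1cc(OC)cc(Oc2cc(O)c(C(=O)OC)c(CCCCCCC)c2OC)c1C(=O)OC | intermediate
20 | tripotassium salt of the target (two carboxylates and the phenoxide) | CCCCCCCc1cc(OC)cc(Oc2cc([O-])c(C(=O)[O-])c(CCCCCCC)c2OC)c1C(=O)[O-].[K+].[K+].[K+] | intermediate (not isolated)
21 | 4-(2-carboxy-3-heptyl-5-methoxyphenoxy)-2-heptyl-6-hydroxy-3-methoxybenzoic acid (achiral) | CCCCCCCc1cc(OC)cc(Oc2cc(O)c(C(=O)O)c(CCCCCCC)c2OC)c1C(=O)O | target

## Count and risks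
Total steps: 9.
Longest linear sequence: 7 (steps 1, 2, 4, 5, 7, 8, 9).

**Step 7 is the most likely to fail.**
- The risks are that the quinone is base-sensitive, the nitronate may displace aryloxide at C4, adduct 15 may exchange electrons with unreacted 11, and 16 may be trapped before it tautomerises.
- The fallback sets out from 11 and comes back at 18. It keeps the same bond and the same polarity reversal but replaces the anionic donor by a neutral, nucleophilic acyl radical.
- Irradiation of 11 with excess heptanal in benzene under argon (photochemical quinone–aldehyde acylation) places the acyl group on the most electron-poor free carbon, C6. This gives methyl 2-heptanoyl-4-[3-heptyl-5-methoxy-2-(methoxycarbonyl)phenoxy]-3,6-dihydroxybenzoate F1.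
- Ionic hydrogenation of this ortho-hydroxyaryl ketone with Et3SiH in CF3CO2H then gives 18.

**Step 4 is next.**
- The risk is that a chelated, ester-deactivated phenol must couple with a bromide that carries an ortho methoxy group.
- The fallback sets out from 8 and comes back at 10. It replaces copper catalysis by metal-free ligand coupling on trivalent iodine, which tolerates and even profits from ortho substituents.
- Iodination of 8 (N-iodosuccinimide, CF3CO2H, MeCN) gives methyl 4-iodo-2,5-dimethoxybenzoate F2.
- Oxidation with mCPBA and TsOH followed by 1,3,5-trimethoxybenzene gives [2,5-dimethoxy-4-(methoxycarbonyl)phenyl](2,4,6-trimethoxyphenyl)iodonium 4-methylbenzenesulfonate F3.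
- Treating F3 with 7 and K2CO3 in toluene at 50 °C transfers the less electron-rich aryl group to the phenoxide and gives 10.

**Step 5 is third.**
- The risks are that the ester slows the oxidation, and that the activated quinone may add water or lose the aryloxy group in the acidic aqueous medium.
- The fallback sets out from 10 and comes back at 11. It splits the task into a chelation-directed demethylation and a much easier phenol oxidation.
- BCl3 in CH2Cl2 (−78 to 0 °C) cleaves only the methoxy group ortho to the ring B ester. This gives methyl 4-[3-heptyl-5-methoxy-2-(methoxycarbonyl)phenoxy]-2-hydroxy-5-methoxybenzoate F4.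
- Brief treatment of this para-methoxyphenol with PhI(OAc)2 in MeCN–H2O at 0 °C gives 11.

## Further compounds
F1 | step 7 | methyl 2-heptanoyl-4-[3-heptyl-5-methoxy-2-(methoxycarbonyl)phenoxy]-3,6-dihydroxybenzoate | CCCCCCCc1cc(OC)cc(Oc2cc(O)c(C(=O)OC)c(C(=O)CCCCCC)c2O)c1C(=O)OC
F2 | step 4 | methyl 4-iodo-2,5-dimethoxybenzoate | COC(=O)c1cc(OC)c(I)cc1OC
F3 | step 4 | [2,5-dimethoxy-4-(methoxycarbonyl)phenyl](2,4,6-trimethoxyphenyl)iodonium 4-methylbenzenesulfonate | COC(=O)c1cc(OC)c([I+]c2c(OC)cc(OC)cc2OC)cc1OC.Cc1ccc(cc1)S(=O)(=O)[O-]
F4 | step 5 | methyl 4-[3-heptyl-5-methoxy-2-(methoxycarbonyl)phenoxy]-2-hydroxy-5-methoxybenzoate | CCCCCCCc1cc(OC)cc(Oc2cc(O)c(C(=O)OC)cc2OC)c1C(=O)OC
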